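Slowness is what to reckon first in this flask, and it can be done by hand.

    L + G + L.G → 2 L.G (k1 = 6.1 L² mol⁻² h⁻¹)
    L + G → L.G (k2 = 9.8 × 10⁻⁴ L mol⁻¹ h⁻¹)
    L.G → D (k3 = 0.44 h⁻¹)

L 0.10 M; G 0.500 M; time 3.0 d

- at 3.0 d, what has stopped the reaction, if anything has (it is still moving / forward and back rates have come level / all of L has reacted / G has run out first)
- the D standing at 3.0 d, as a percentage of the L charged

- the reaction counts as stopped when no species that holds the L changes by six tenths of a point or more over the second half of the time
- run time (flask): 3.0 d

The autocatalytic step needs L.G, but the flask is charged with none, so the uncatalysed step must seed it. By itself that step gives L a half-life of 58.9 d, far longer than the run. L.G decays to D with a half-life of 0.0656 d, so the question is how many successors one L.G makes before it goes. The constant of the autocatalytic step times the charges of L and G, over the decay constant, gives 0.693: the loop gain. It is below one, so L.G holds a quasi-steady level and each seed counts 3.26 times.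

The fraction of the charge leaking to D is then 0.00160 h⁻¹, after a lag of 7.41 h. Kept up, that leak would take 10.3%. But the gain sinks with L to 0.622, where the leak is 0.00116 h⁻¹. The mean of the two leaks gives 8.91% as D in this reckoning. Even the lower leak takes 4.18% of the charge over the second half of the time, so this reckoning has the reaction still moving.

The forecast, a separate estimate, says it is still moving and 8.7%, less than the reckoning here, from “a slow, gradually declining leak of L to D”.

The simulation gives it is still moving and 8.88%.

At 3.00 d this flask holds L at 90.9% and G at 98.2% of their charges, which puts its gain at 0.619. The neighbour charged with 0.40 M of L starts at a gain of 2.77, above one, so the leak reckoning yields no steady level there. At 3.00 d that neighbour holds 71.2% of the L charged as D and 28.8% as L, and its L and G, with G at 43.0% of its own charge, then stand at a gain of 0.344.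

All constants were chosen freely; the flask was simulated.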